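## Retrosynthetic overview

1. The target is traced back to a cis-3,4-disubstituted γ-lactone: lactone → lactol acetate, dioxolane → CH(OAc)CO2Me, C8 ketone → exocyclic methylene.
2. The oxolane C3′–C4′ bond and both of its stereocentres come from an Ireland–Claisen [3,3] rearrangement of an ester between a hydroazulenyl-acetic acid and a D-mannitol-derived (S)-allylic alcohol.
3. The quaternary C1–CH2 bond comes from an anionic oxy-Cope [3,3] rearrangement of the prenyl Grignard adduct of a bicyclic enone; the prenyl group is then cut down to CH2CO2H.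
4. The seven-membered ring comes from ring-closing metathesis followed by radical hydromethylation (gem-dimethyl); the cyclopentene comes from aldol condensation of the keto aldehyde from (+)-limonene oxide.
5. Ring order: cyclopentene → cycloheptene → γ-lactone/oxolane.

Assumption: (+)-limonene oxide and 1,2:5,6-di-O-isopropylidene-D-mannitol are bought as single enantiomers. Locants follow the target: hydroazulene C1 (quaternary C–CH3), C3a/C8a (ring fusion), C4 (CMe2), C8 (C=O, later C=CH2); oxolane C2′ (acetal), C3′ (on C1), C4′, C5′; α is the face of H-3a.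

## Route

Step 1
Reactants: 1 (4R)-limonene 1,2-oxide ((+)-limonene oxide; cis/trans epoxide mixture)
Product: 2 (3R)-6-oxo-3-(prop-1-en-2-yl)heptanal
Conditions: H5IO6, THF/H2O, 0 → 25 °C
Reagents that add atoms: water, O
Why: Periodic acid hydrolyses the epoxide and cleaves the diol (Malaprade glycol cleavage); the bought stereocentre and the isopropenyl group are not touched.

Step 2
Reactants: 2 (3R)-6-oxo-3-(prop-1-en-2-yl)heptanal
Product: 3 (5S)-2-methyl-5-(prop-1-en-2-yl)cyclopent-1-ene-1-carbaldehyde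
Conditions: piperidine (cat.), AcOH (cat.), toluene, 60 °C
Reagents that add atoms: none
Why: Enamine-mediated intramolecular aldol condensation (aldehyde α-carbon onto the methyl ketone, 5-ring) gives the conjugated enal; the stereocentre is not α to a carbonyl and is kept.

Step 3
Reactants: 3 (5S)-2-methyl-5-(prop-1-en-2-yl)cyclopent-1-ene-1-carbaldehyde
Product: 4 1-[(5S)-2-methyl-5-(prop-1-en-2-yl)cyclopent-1-en-1-yl]pent-4-en-1-ol (both carbinol epimers)
Conditions: CH2=CHCH2CH2MgBr, THF, −78 °C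
Reagents that add atoms: but-3-en-1-ylmagnesium bromide, C=CCC[Mg]Br
Why: Grignard 1,2-addition to the enal brings in C5–C7; the new carbinol centre is removed in the next step.

Step 4
Reactants: 4 1-[(5S)-2-methyl-5-(prop-1-en-2-yl)cyclopent-1-en-1-yl]pent-4-en-1-ol
Product: 5 1-[(5S)-2-methyl-5-(prop-1-en-2-yl)cyclopent-1-en-1-yl]pent-4-en-1-one
Conditions: MnO2, CH2Cl2, 25 °C
Reagents that add atoms: none
Why: Selective oxidation of the allylic alcohol to the dienone; the alkenes are inert to MnO2.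

Step 5
Reactants: 5 1-[(5S)-2-methyl-5-(prop-1-en-2-yl)cyclopent-1-en-1-yl]pent-4-en-1-one
Product: 6 (3aS)-1,4-dimethyl-3,3a,6,7-tetrahydroazulen-8(2H)-one (C1=C8a and C4=C5 double bonds; H-3a α)
Conditions: second-generation Grubbs catalyst (5 mol %), CH2Cl2 (0.005 M), 40 °C
Reagents that add atoms: none
Why: Ring-closing metathesis of the isopropenyl and terminal alkene closes the seven-membered ring; the tetrasubstituted enone alkene does not take part.

Step 6
Reactants: 6 (3aS)-1,4-dimethyl-3,3a,6,7-tetrahydroazulen-8(2H)-one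
Product: 8 (3aS)-1,4,4-trimethyl-3,3a,4,5,6,7-hexahydroazulen-8(2H)-one, via sulfonylhydrazide adduct 7 (not isolated)
Conditions: Fe(acac)3 (30 mol %), PhSiH3, CH2=N–NHSO2Mes, EtOH/THF, 25 °C; then MeOH, 60 °C
Reagents that add atoms: formaldehyde mesitylenesulfonylhydrazone, C=NNS(=O)(=O)c1c(C)cc(C)cc1C
Why: Hydrogen-atom-transfer hydromethylation (Baran): Markovnikov H-atom transfer to the electron-rich C4=C5 alkene gives the tertiary C4 radical, which adds to the hydrazone; loss of sulfinate and N2 leaves the gem-dimethyl group, and the electron-poor tetrasubstituted enone is not attacked.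

Step 7
Reactants: 8 (3aS)-1,4,4-trimethyl-3,3a,4,5,6,7-hexahydroazulen-8(2H)-one
Product: 9 (3aS)-1,4,4-trimethyl-8-(2-methylbut-3-en-2-yl)-2,3,3a,4,5,6,7,8-octahydroazulen-8-ol (C8 side chain α; OH β)
Conditions: prenylMgCl, THF, −78 °C
Reagents that add atoms: 3-methylbut-2-en-1-ylmagnesium chloride, CC(C)=CC[Mg]Cl
Why: The allylic Grignard adds 1,2 through its γ-carbon (SE2′); the C4–C7 bridge is held on the β-face by C3a, so attack is expected from the α-face.

Step 8
Reactants: 9 (3aS)-1,4,4-trimethyl-8-(2-methylbut-3-en-2-yl)-2,3,3a,4,5,6,7,8-octahydroazulen-8-ol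
Product: 12 1β,4,4-trimethyl-1α-(3-methylbut-2-en-1-yl)-cis-perhydroazulen-8-one (H-3a and H-8a α), via potassium alkoxide 10 (not isolated), via potassium enolate 11 (not isolated)
Conditions: KH, 18-crown-6, THF, 0 → 25 °C; then aq. NH4Cl, −78 °C
Reagents that add atoms: none
Why: Anionic oxy-Cope [3,3] rearrangement moves the allyl unit suprafacially from C8 to C1, so the α-configured carbinol gives the quaternary centre with CH2 α and CH3 β; protonation of the enolate on the convex α-face gives the cis ring fusion.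

Step 9
Reactants: 12 1β,4,4-trimethyl-1α-(3-methylbut-2-en-1-yl)-cis-perhydroazulen-8-one
Product: 13 2-(1β,4,4-trimethyl-8-oxo-cis-perhydroazulen-1α-yl)acetic acid
Conditions: RuCl3 (cat.), NaIO4, CCl4/MeCN/H2O, 25 °C
Reagents that add atoms: sodium periodate, [Na+].[O-]I(=O)(=O)=O; water, O
Why: RuO4 cleavage (Sharpless conditions) of the trisubstituted alkene gives the acid and acetone; ketone and stereocentres are untouched.

Step 10
Reactants: 14 1,2:5,6-di-O-isopropylidene-D-mannitol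
Product: 15 (4S,4′S)-4,4′-[(E)-ethene-1,2-diyl]bis(2,2-dimethyl-1,3-dioxolane)
Conditions: PPh3, I2, imidazole, toluene, 110 °C
Reagents that add atoms: none
Why: Garegg–Samuelsson deoxygenation of the threo-3,4-diol gives the (E)-alkene; the two dioxolane stereocentres are bought with mannitol.

Step 11
Reactants: 15 (4S,4′S)-4,4′-[(E)-ethene-1,2-diyl]bis(2,2-dimethyl-1,3-dioxolane)
Product: 16 (2S,3E)-4-[(4S)-2,2-dimethyl-1,3-dioxolan-4-yl]but-3-ene-1,2-diol
Conditions: AcOH/H2O (3:2), 25 °C, stopped at about 50 % conversion (15 recycled)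
Reagents that add atoms: none
Why: Acid hydrolysis of one acetonide; the substrate is C2-symmetric, so either acetonide gives the same diol.

Step 12
Reactants: 16 (2S,3E)-4-[(4S)-2,2-dimethyl-1,3-dioxolan-4-yl]but-3-ene-1,2-diol
Product: 17 (2S,3E)-1-[(tert-butyldimethylsilyl)oxy]-4-[(4S)-2,2-dimethyl-1,3-dioxolan-4-yl]but-3-en-2-ol
Conditions: TBSCl, imidazole, CH2Cl2, −20 °C
Reagents that add atoms: tert-butyldimethylsilyl chloride, CC(C)(C)[Si](C)(C)Cl
Why: Selective silylation of the primary hydroxyl leaves the secondary allylic alcohol free.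

Step 13
Reactants: 13 2-(1β,4,4-trimethyl-8-oxo-cis-perhydroazulen-1α-yl)acetic acid; 17 (2S,3E)-1-[(tert-butyldimethylsilyl)oxy]-4-[(4S)-2,2-dimethyl-1,3-dioxolan-4-yl]but-3-en-2-ol
Product: 18 (2S,3E)-1-[(tert-butyldimethylsilyl)oxy]-4-[(4S)-2,2-dimethyl-1,3-dioxolan-4-yl]but-3-en-2-yl 2-(1β,4,4-trimethyl-8-oxo-cis-perhydroazulen-1α-yl)acetate
Conditions: DCC, DMAP (cat.), CH2Cl2, 25 °C
Reagents that add atoms: none
Why: Steglich esterification; the carbinol keeps its configuration.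

Step 14
Reactants: 18 the allylic ester from step 13
Product: 21 (2R,3S,4E)-6-[(tert-butyldimethylsilyl)oxy]-3-[(4S)-2,2-dimethyl-1,3-dioxolan-4-yl]-2-(1β,4,4-trimethyl-8-oxo-cis-perhydroazulen-1α-yl)hex-4-enoic acid, via silyl ketene acetal 19 (not isolated), via silyl ester 20 (not isolated)
Conditions: LDA (2.5 equiv), Me3SiCl/Et3N, THF, −78 → 50 °C; then 10 % aq. citric acid
Reagents that add atoms: none
Why: Ireland–Claisen [3,3] rearrangement through a chair: LDA/THF gives the E(O)-enolate and the (E)-alkene with the carbinol CH2OTBS group equatorial transfers C–O chirality to the new C3 centre, while the chair relays it to C2 (anti, which is cis on the later oxolane); the ketone is held as its C7=C8 trimethylsilyl enol ether and returns on work-up.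

Step 15
Reactants: 21 the hexenoic acid from step 14
Product: 24 (3R,4R)-4-[(4S)-2,2-dimethyl-1,3-dioxolan-4-yl]-3-(1β,4,4-trimethyl-8-oxo-cis-perhydroazulen-1α-yl)oxolan-2-one, via aldehyde acid 22 (not isolated), via hydroxy acid 23 (not isolated)
Conditions: O3, CH2Cl2/EtOH (7:3), −78 °C; then NaBH4, −78 °C; then TsOH (cat.), CH2Cl2, 25 °C
Reagents that add atoms: ozone, [O-][O+]=O
Why: Ozonolysis of the only alkene with low-temperature borohydride work-up reduces the aldehyde but not the hindered ketone, and the γ-hydroxy acid lactonises; no stereocentre is touched.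

Step 16
Reactants: 24 the keto lactone from step 15
Product: 25 (3R,4R)-4-[(4S)-2,2-dimethyl-1,3-dioxolan-4-yl]-3-[(1R,3aR,8aS)-1,4,4-trimethyl-8-methylidenedecahydroazulen-1-yl]oxolan-2-one
Conditions: Zn, CH2Br2, TiCl4, THF/CH2Cl2, 0 → 25 °C
Reagents that add atoms: dibromomethane, BrCBr
Why: Lombardo methylenation is non-basic and ketone-selective, so the lactone is spared and neither C3′ nor C8a epimerises.

Step 17
Reactants: 25 the methylene lactone from step 16
Product: 26 (3R,4R)-4-[(4S)-2,2-dimethyl-1,3-dioxolan-4-yl]-3-[(1R,3aR,8aS)-1,4,4-trimethyl-8-methylidenedecahydroazulen-1-yl]oxolan-2-ol (both anomers)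
Conditions: i-Bu2AlH (1.1 equiv), CH2Cl2, −78 °C
Reagents that add atoms: none
Why: Partial reduction of the γ-lactone to the lactol; it is the only reducible group.

Step 18
Reactants: 26 the lactol from step 17
Product: 27 (1S)-1-[(3R,4R)-5-methoxy-4-[(1R,3aR,8aS)-1,4,4-trimethyl-8-methylidenedecahydroazulen-1-yl]oxolan-3-yl]ethane-1,2-diol (both anomers)
Conditions: CSA (10 mol %), MeOH, 0 → 25 °C
Reagents that add atoms: methanol, CO
Why: Fischer glycosidation protects the lactol as its methyl acetal and the same acid methanolyses the acetonide.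

Step 19
Reactants: 27 the methyl acetal diol from step 18
Product: 28 (2S)-2-hydroxy-2-[(3R,4R)-5-methoxy-4-[(1R,3aR,8aS)-1,4,4-trimethyl-8-methylidenedecahydroazulen-1-yl]oxolan-3-yl]acetic acid
Conditions: TEMPO (20 mol %), PhI(OAc)2, NaHCO3, MeCN/H2O, 0 → 25 °C
Reagents that add atoms: water, O
Why: Oxoammonium oxidation takes the primary alcohol to the acid and leaves the secondary alcohol, the acetal (buffered) and the alkene.

Step 20
Reactants: 28 the hydroxy acid from step 19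
Product: 29 methyl (2S)-2-hydroxy-2-[(3R,4R)-5-methoxy-4-[(1R,3aR,8aS)-1,4,4-trimethyl-8-methylidenedecahydroazulen-1-yl]oxolan-3-yl]acetate
Conditions: Me3SiCHN2, MeOH/toluene, 0 °C
Reagents that add atoms: (trimethylsilyl)diazomethane, C[Si](C)(C)C=[N+]=[N-]
Why: Mild methylation of the carboxylic acid; nothing else reacts.

Step 21
Reactants: 29 the methyl ester from step 20
Product: 30 methyl (2S)-2-hydroxy-2-[(3R,4R)-5-hydroxy-4-[(1R,3aR,8aS)-1,4,4-trimethyl-8-methylidenedecahydroazulen-1-yl]oxolan-3-yl]acetate (both anomers)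
Conditions: 0.1 M HCl, THF/H2O, 25 °C
Reagents that add atoms: water, O
Why: Acetal hydrolysis frees the lactol; ester and exocyclic alkene survive dilute acid.

Step 22
Reactants: 30 the lactol from step 21
Product: 31 methyl (2S)-2-acetoxy-2-[(3R,4R,5R)-5-acetoxy-4-[(1R,3aR,8aS)-1,4,4-trimethyl-8-methylidenedecahydroazulen-1-yl]oxolan-3-yl]acetate (CNP0222222.1)
Conditions: Ac2O, pyridine, DMAP (cat.), CH2Cl2, 0 → 25 °C
Reagents that add atoms: acetic anhydride, CC(=O)OC(C)=O
Why: Acetylation of both hydroxyls; the equilibrating lactol is expected to be acylated mainly trans to the bulky C4 substituent (the 5R anomer), with the minor anomer removed by chromatography.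

## Compound list

1 | (4R)-limonene 1,2-oxide | CC(=C)[C@@H]1CCC2(C)OC2C1 | starting material
2 | (3R)-6-oxo-3-(prop-1-en-2-yl)heptanal | CC(=C)[C@H](CCC(C)=O)CC=O | intermediate
3 | (5S)-2-methyl-5-(prop-1-en-2-yl)cyclopent-1-ene-1-carbaldehyde | CC(=C)[C@@H]1CCC(C)=C1C=O | intermediate
4 | 1-[(5S)-2-methyl-5-(prop-1-en-2-yl)cyclopent-1-en-1-yl]pent-4-en-1-ol | CC(=C)[C@@H]1CCC(C)=C1C(O)CCC=C | intermediate
5 | 1-[(5S)-2-methyl-5-(prop-1-en-2-yl)cyclopent-1-en-1-yl]pent-4-en-1-one | CC(=C)[C@@H]1CCC(C)=C1C(=O)CCC=C | intermediate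
6 | (3aS)-1,4-dimethyl-3,3a,6,7-tetrahydroazulen-8(2H)-one | CC1=CCCC(=O)C2=C(C)CC[C@@H]12 | intermediate
7 | sulfonylhydrazide adduct at C4 (C4 epimers) | Cc1cc(C)c(c(C)c1)S(=O)(=O)NNCC1(C)CCCC(=O)C2=C(C)CC[C@@H]12 | intermediate
8 | (3aS)-1,4,4-trimethyl-3,3a,4,5,6,7-hexahydroazulen-8(2H)-one | CC1(C)CCCC(=O)C2=C(C)CC[C@@H]12 | intermediate
9 | 8α-(2-methylbut-3-en-2-yl) tertiary alcohol of 8 | CC1(C)CCC[C@](O)(C(C)(C)C=C)C2=C(C)CC[C@@H]12 | intermediate
10 | potassium alkoxide of 9 | CC1(C)CCC[C@]([O-])(C(C)(C)C=C)C2=C(C)CC[C@@H]12.[K+] | intermediate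
11 | potassium C8 enolate of 12 | [K+].[O-]C1=C2[C@](C)(CC=C(C)C)CC[C@H]2C(C)(C)CCC1 | intermediate
12 | 1β,4,4-trimethyl-1α-(3-methylbut-2-en-1-yl)-cis-perhydroazulen-8-one | O=C1CCCC(C)(C)[C@@H]2CC[C@@](C)(CC=C(C)C)[C@H]12 | intermediate
13 | 2-(1β,4,4-trimethyl-8-oxo-cis-perhydroazulen-1α-yl)acetic acid | O=C1CCCC(C)(C)[C@@H]2CC[C@@](C)(CC(=O)O)[C@H]12 | intermediate
14 | 1,2:5,6-di-O-isopropylidene-D-mannitol | CC1(C)OC[C@@H](O1)[C@@H](O)[C@H](O)[C@H]1COC(C)(C)O1 | starting material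
15 | (4S,4′S)-4,4′-[(E)-ethene-1,2-diyl]bis(2,2-dimethyl-1,3-dioxolane) | CC1(C)OC[C@@H](O1)/C=C/[C@H]1COC(C)(C)O1 | intermediate
16 | (2S,3E)-4-[(4S)-2,2-dimethyl-1,3-dioxolan-4-yl]but-3-ene-1,2-diol | OC[C@@H](O)/C=C/[C@H]1COC(C)(C)O1 | intermediate
17 | (2S,3E)-1-[(tert-butyldimethylsilyl)oxy]-4-[(4S)-2,2-dimethyl-1,3-dioxolan-4-yl]but-3-en-2-ol | CC(C)(C)[Si](C)(C)OC[C@@H](O)/C=C/[C@H]1COC(C)(C)O1 | intermediate
18 | allylic ester of 13 with 17 | O=C1CCCC(C)(C)[C@@H]2CC[C@@](C)(CC(=O)O[C@H](CO[Si](C)(C)C(C)(C)C)/C=C/[C@H]3COC(C)(C)O3)[C@H]12 | intermediate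
19 | (E)-O-trimethylsilyl ketene acetal of 18 with C7=C8 trimethylsilyl enol ether | C[Si](C)(C)OC1=CCCC(C)(C)[C@@H]2CC[C@@](C)(/C=C(/O[Si](C)(C)C)O[C@H](CO[Si](C)(C)C(C)(C)C)/C=C/[C@H]3COC(C)(C)O3)[C@H]12 | intermediate
20 | trimethylsilyl ester of 21 with C7=C8 trimethylsilyl enol ether | C[Si](C)(C)OC1=CCCC(C)(C)[C@@H]2CC[C@@](C)([C@H](C(=O)O[Si](C)(C)C)[C@H](/C=C/CO[Si](C)(C)C(C)(C)C)[C@H]3COC(C)(C)O3)[C@H]12 | intermediate
21 | (2R,3S,4E)-6-[(tert-butyldimethylsilyl)oxy]-3-[(4S)-2,2-dimethyl-1,3-dioxolan-4-yl]-2-(1β,4,4-trimethyl-8-oxo-cis-perhydroazulen-1α-yl)hex-4-enoic acid | O=C1CCCC(C)(C)[C@@H]2CC[C@@](C)([C@H](C(=O)O)[C@H](/C=C/CO[Si](C)(C)C(C)(C)C)[C@H]3COC(C)(C)O3)[C@H]12 | intermediate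
22 | aldehyde acid from ozonolysis of 21 | O=C1CCCC(C)(C)[C@@H]2CC[C@@](C)([C@H](C(=O)O)[C@H](C=O)[C@H]3COC(C)(C)O3)[C@H]12 | intermediate
23 | γ-hydroxy acid from reduction of 22 | O=C1CCCC(C)(C)[C@@H]2CC[C@@](C)([C@H](C(=O)O)[C@H](CO)[C@H]3COC(C)(C)O3)[C@H]12 | intermediate
24 | (3R,4R)-4-[(4S)-2,2-dimethyl-1,3-dioxolan-4-yl]-3-(1β,4,4-trimethyl-8-oxo-cis-perhydroazulen-1α-yl)oxolan-2-one | O=C1CCCC(C)(C)[C@@H]2CC[C@@](C)([C@@H]3C(=O)OC[C@@H]3[C@H]4COC(C)(C)O4)[C@H]12 | intermediate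
25 | 8-methylidene analogue of 24 | C=C1CCCC(C)(C)[C@@H]2CC[C@@](C)([C@@H]3C(=O)OC[C@@H]3[C@H]4COC(C)(C)O4)[C@H]12 | intermediate
26 | lactol of 25 (both anomers) | C=C1CCCC(C)(C)[C@@H]2CC[C@@](C)([C@@H]3C(O)OC[C@@H]3[C@H]4COC(C)(C)O4)[C@H]12 | intermediate
27 | methyl acetal diol (both anomers) | C=C1CCCC(C)(C)[C@@H]2CC[C@@](C)([C@@H]3C(OC)OC[C@@H]3[C@H](O)CO)[C@H]12 | intermediate
28 | methyl acetal α-hydroxy acid | C=C1CCCC(C)(C)[C@@H]2CC[C@@](C)([C@@H]3C(OC)OC[C@@H]3[C@H](O)C(=O)O)[C@H]12 | intermediate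
29 | methyl acetal α-hydroxy methyl ester | C=C1CCCC(C)(C)[C@@H]2CC[C@@](C)([C@@H]3C(OC)OC[C@@H]3[C@H](O)C(=O)OC)[C@H]12 | intermediate
30 | lactol α-hydroxy methyl ester (both anomers) | C=C1CCCC(C)(C)[C@@H]2CC[C@@](C)([C@@H]3C(O)OC[C@@H]3[C@H](O)C(=O)OC)[C@H]12 | intermediate
31 | methyl (2S)-2-acetoxy-2-[(3R,4R,5R)-5-acetoxy-4-[(1R,3aR,8aS)-1,4,4-trimethyl-8-methylidenedecahydroazulen-1-yl]oxolan-3-yl]acetate | C=C1CCCC(C)(C)[C@@H]2CC[C@@](C)([C@@H]3[C@@H](OC(C)=O)OC[C@@H]3[C@H](OC(C)=O)C(=O)OC)[C@H]12 | target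

## Summary

Total step count: 22. Longest linear sequence: 19 (steps 1–9 and 13–22; steps 10–12 make the allylic alcohol).

Steps most likely to fail:

Step 6 (hydromethylation next to an enone). The fallback sets out from 6 and comes back at 8. Et2Zn/CH2I2 cyclopropanates only the electron-rich C4=C5 alkene to give the cyclopropane-fused enone F1. Hydrogenolysis (H2, PtO2, AcOH) then cleaves the less substituted CH2–C5 bond, leaving the ring CH2 as the second methyl on C4 and giving 8; any C8 carbinol formed is re-oxidised with MnO2.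

Step 8 (the α-face selectivity set in step 7 is a prediction, retro-allylation can compete, and the ring fusion is set by protonation). The fallback sets out from 8 and comes back at 13. Irradiation of 8 with allene (THF, −78 °C, Pyrex) gives the head-to-head [2+2] photoadduct F2. Ozonolysis (O3, then Me2S) gives the cyclobutanone F3, NaOMe/MeOH opens this 1,3-diketone by retro-Claisen cleavage to the keto ester F4, and LiOH gives 13.

Step 14 (ester enolisation beside a free ketone and a crowded chair with the tertiary-alkyl group inside). The fallback sets out from 12 and comes back at 27. Me3SiCH2MgCl/CeCl3 adds to the ketone to give the β-hydroxysilane F5 (either C8 epimer serves), so no ketone remains. RuCl3/NaIO4 gives the acid F6, DCC/DMAP with 17 the ester F7, the same Ireland–Claisen conditions (3.5 equiv LDA) the rearranged acid F8, ozonolysis/NaBH4/lactonisation the lactone F9, and i-Bu2AlH the lactol F10. CSA in MeOH then effects Peterson elimination to the exocyclic methylene together with acetonide methanolysis and glycosidation, giving 27 and making step 16 unnecessary.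

Further compounds
F1 | step 6 | cyclopropane-fused enone (CH2 bridging C4 and C5 of 6; cyclopropane face unassigned) | CC12CC1CCC(=O)C3=C(C)CC[C@@H]23
F2 | step 8 | allene photoadduct of 8 (cyclobutane across C1 and C8a on the α-face; methylidene carbon on C8a) | O=C1CCCC(C)(C)[C@@H]2CC[C@@]3(C)CC(=C)[C@@]123
F3 | step 8 | cyclobutanone from F2 | O=C1CCCC(C)(C)[C@@H]2CC[C@@]3(C)CC(=O)[C@@]123
F4 | step 8 | methyl 2-(1β,4,4-trimethyl-8-oxo-cis-perhydroazulen-1α-yl)acetate | O=C1CCCC(C)(C)[C@@H]2CC[C@@](C)(CC(=O)OC)[C@H]12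
F5 | step 14 | 8-hydroxy-8-[(trimethylsilyl)methyl] analogue of 12 (C8 epimers) | C[Si](C)(C)CC1(O)CCCC(C)(C)[C@@H]2CC[C@@](C)(CC=C(C)C)[C@H]12
F6 | step 14 | 8-hydroxy-8-[(trimethylsilyl)methyl] analogue of 13 | C[Si](C)(C)CC1(O)CCCC(C)(C)[C@@H]2CC[C@@](C)(CC(=O)O)[C@H]12
F7 | step 14 | 8-hydroxy-8-[(trimethylsilyl)methyl] analogue of 18 | C[Si](C)(C)CC1(O)CCCC(C)(C)[C@@H]2CC[C@@](C)(CC(=O)O[C@H](CO[Si](C)(C)C(C)(C)C)/C=C/[C@H]3COC(C)(C)O3)[C@H]12
F8 | step 14 | 8-hydroxy-8-[(trimethylsilyl)methyl] analogue of 21 | C[Si](C)(C)CC1(O)CCCC(C)(C)[C@@H]2CC[C@@](C)([C@H](C(=O)O)[C@H](/C=C/CO[Si](C)(C)C(C)(C)C)[C@H]3COC(C)(C)O3)[C@H]12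
F9 | step 14 | 8-hydroxy-8-[(trimethylsilyl)methyl] analogue of 24 | C[Si](C)(C)CC1(O)CCCC(C)(C)[C@@H]2CC[C@@](C)([C@@H]3C(=O)OC[C@@H]3[C@H]4COC(C)(C)O4)[C@H]12
F10 | step 14 | lactol of F9 (both anomers) | C[Si](C)(C)CC1(O)CCCC(C)(C)[C@@H]2CC[C@@](C)([C@@H]3C(O)OC[C@@H]3[C@H]4COC(C)(C)O4)[C@H]12
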